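Assumption 1: the target is drawn without axial configuration, so the route aims at the racemic atropisomer. The methyl-bearing sp3 carbon of ring A2 in compounds 18 to 22 is racemic and disappears on aromatisation.

Assumption 2: 4-(benzyloxy)-3-methoxybenzaldehyde 1 (O-benzylvanillin) is taken as an article of commerce; it is otherwise one benzylation from vanillin.

Locants: half A is unprimed (C1 to C8, C4a, C8a), half B is primed (C1' to C8', C4a', C8a'). For pyrone 19, "pyrone C3" and "pyrone C6" are C3 and C8a of the chromene name, and "pyrone C5" is C4a.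

## The problem

Compound 25 is an unsymmetrical 4,1'-linked binaphthalene. Half A is 1-methoxy-6-methylnaphthalene-3,8-diol bonded through C4; half B is 5'-methoxy-2'-methylnaphthalene-4',6'-diol bonded through C1'. The bond between the halves is flanked by C3–OH and the peri C5–H on one side and by the C2' methyl group and the peri C8'–H on the other. A plan that joins two finished naphthalenes must therefore force a coupling through four flanking groups, after halogenating and metalating each half at one specific position. There is no stereocentre; the only stereogenic element is this hindered axis, which is unspecified, so no element of the molecule has to control another. The real selectivity problem is the oxygen pattern. C1–OMe must be told apart from C3–OH and C8–OH, and C5'–OMe lies between C4'–OH and C6'–OH, so late selective methylation or demethylation is not available. The free tetraphenol is electron-rich and will oxidise in air under basic conditions, and its peri-methoxy groups will not survive strong Lewis acids; the phenols should be released last under neutral conditions. The feature that opens the structure is ring A1 (C1 to C4, C4a, C8a): a benzene ring with oxygen at C1 and C3 and the aryl group at C4, fused to ring A2 (C5 to C8), whose C8 oxygen, C6 methyl group and carbon skeleton are those of 5-methylcyclohexane-1,3-dione 16. Ring A1 can therefore be built last by cycloaddition and loss of CO2. The dione-fused 5-acyl-2-pyrone brings C1–OMe and the C8 carbonyl; an oxygen-substituted arylalkyne from half B brings C3–O and the biaryl bond.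

## Retrosynthesis

**Unmasking (25 ⇒ 24 ⇒ 23).** Only the O–benzyl bonds at O4' and O6' and the O–Si bond at O3 are cut. Benzyl is chosen because the half-B oxygens must pass hydride, organolithium, radical and thermal steps and then be freed without acid next to the peri-methoxy groups. The silyl group is not an added protecting group but the residue of the ynol ether. Compounds 24 and 23 are no simpler in skeleton, but they are stable ethers. The forward steps (fluoride, then H2 over Pd/C) must leave the aryl methyl ethers and the naphthalene rings alone.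

**Ring A2 aromaticity (23 ⇒ 21, through 22).** No carbon–carbon bond is cut; the C6–C7 unsaturation is removed, which turns the C8 naphthol into tetralone 21. This is preferred to keeping ring A2 aromatic because a benzo-fused pyrone would not act as a diene, whereas a cyclohexanone-fused pyrone does and comes from a dione. Ring A2 then maps carbon for carbon onto dione 16; the transient C6 stereocentre is of no consequence. The forward reaction is one dehydrogenation, regiodefined because the ketone can enolise only toward C7. It must be chemoselective beside electron-rich arenes, which is why it is routed through silyl enol ether 22.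

**Key disconnection (21 ⇒ 19 + 15, through 20).** Bonds C2–C3 and C4–C4a are cut and CO2 is added back across C2 and C4a, giving bridged lactone 20 and then pyrone 19 and siloxyalkyne 15. The neighbouring cut at C4–C1' would need two finished naphthalenes and a coupling through four flanking groups. A cut in ring A2 would leave a hexasubstituted benzene to be assembled. The chosen cut forms the hindered bond from a linear sp carbon and delivers C1–OMe, C3–OSi and C8=O already differentiated. The precursors are much simpler: 19 is two steps from commodity chemicals, and 15 is half B plus two carbons. The forward reaction needs the aryl-bearing alkyne carbon to bond to pyrone C6 and needs enough diene reactivity below the decomposition range of the ynol ether.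

**Pyrone (19 ⇒ 18 ⇒ 16 + 17).** The O–CH3 bond is cut, then the two acyl bonds of the pyrone ring (C–C to the central dione carbon, O–C to the enol oxygen). The symmetric dione 16 allows only one constitution, so this is shorter than any stepwise pyrone assembly. The forward reactions are a C,O-diacylation with malonyl dichloride 17 and methylation of the 4-hydroxyl of 18 rather than of a carbonyl oxygen.

**Siloxyalkyne (15 ⇒ 13 ⇒ 12 ⇒ 10; intermediates 14 and 11).** The O–Si and C–O bonds are cut back to terminal alkyne 13 (acetylide oxidation through ynolate 14). This is preferred to ester homologation because carbonyl addition at C1', between the methyl group and the peri hydrogen, is hindered, whereas the acetylide terminus is remote. The alkyne carbon is cut back to aldehyde 12, and the C1'–CHO bond to arene 10 (formylation through iminium salt 11). Each precursor is one carbon or one heteroatom simpler. The forward formylation must select C1', the alpha position para to O4' and ortho to the methyl group.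

**Methyl group and blocking bromine (10 ⇒ 9 ⇒ 8 ⇒ 7).** The C2' methyl group is traced to an ester carbon and C8'–H to C8'–Br. These are functional-group changes, chosen because the Stobbe synthesis puts an ester exactly at C2', and both carbon–bromine bonds of 9 can be reduced in one radical step. The forward sequence is ester reduction to 8, bromination to 9 and double reduction to 10.

**Ring B1 (7 ⇒ 5 ⇒ 4 ⇒ 2 + 3; 2 ⇒ 1; intermediate 6).** Bond C4'–C4a' (ring closure of half-ester 4) and the C1'=C2' bond (condensation of aldehyde 2 with dimethyl succinate 3) are cut. The bromine of 2, para to the methoxy group, forces the ring to close on the methoxy side and so sets the 5'-OMe/6'-O pattern. Without it the isomeric 6,7-dioxygenated naphthalene would form. The precursors are commercial aldehyde 1 and diester 3. The forward cyclisation must take place at a position flanked by the methoxy group, and the acetate of 5 is exchanged for benzyl through naphthol 6.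

## Roads not taken

**Alternative 1:** Ring B1 is cut at C1'–C2' and C3'–C4'. In the forward sense the C3 anion of arylphthalide A2, which already carries all of half A on the lactone carbon, adds to methyl crotonate A3. The ester enolate then closes on the lactone carbonyl, and acid dehydration gives naphthoate A1.
- Merits: the biaryl bond is made as a bond to an sp3 carbon by carbonyl chemistry; the annulation is anionic and cold; C2'–Me and C4'–OH are fixed by the reagents.
- Weak points: the nucleophile is a tertiary, doubly benzylic anion flanked by the ortho and peri groups of half A, and it must bond to the methyl-bearing β-carbon of A3, a congested and reversible Michael step. A1 carries an ester at C3' that the target lacks, so saponification and decarboxylation of a hindered naphthoate follow. Half A must first be made as a complete, protected, C4-metalated naphthalene with its own oxygen differentiation, so two naphthalene syntheses are needed.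
- Comparison: this road is better in one respect, since it avoids heating a sensitive ynol ether and rests on robust Michael–Claisen chemistry. The chosen plan sets against this that half A costs a two-step pyrone plus the cycloaddition, carries no superfluous carbon, and has its three oxygens differentiated by construction.

**Alternative 2:** Ring A1 is cut at C1–C8a. Forward, the extended enolate of keto ester A5 attacks the side-chain ester through C8a and tautomerisation gives resorcinol A4 fused to the C8 ketone.
- Merits: polyketide-like logic; half B sits on an sp3 carbon in A5, so the axis arises on aromatisation; no heat-sensitive reagent; the same late aromatisation of ring A2 as in the chosen plan.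
- Weak points: the most acidic protons of A5 lie at C2 between ketone and ester, and their removal deactivates the ester, so the closure needs a polyanion reacting at the α-carbon of a dienolate against γ- and O-reactivity. A4 has both C1–OH and C3–OH free; C1–OH is chelated to the C8 ketone, so methylation would favour the wrong oxygen and a protect, methylate, deprotect detour follows. A5 itself, an aryl methine flanked by an enone and a β-keto ester, is hard to assemble and prone to retro-Claisen cleavage.
- Comparison: equal in the endgame and free of the thermal step, but inferior where it matters most, the C1/C3 oxygen differentiation that the pyrone settles in advance.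

**Alternative 3:** Ring A2 is cut at C4a–C5 and C8–C8a. Forward, the aryne from silyl triflate A7 (the ring-A1 biaryl) is trapped by ketene acetal diene A8; loss of methanol and of the silyl group gives A6 with ring A2 aromatic and C8–OH free.
- Merits: no dehydrogenation; C8–OH emerges free and differentiated; the endgame is a single hydrogenolysis; the C1 methoxy group polarises the aryne so that the nucleophilic diene terminus goes to C4a.
- Weak points: the biaryl bond must be made beforehand by cross-coupling onto a hexasubstituted benzene bearing ortho silyl and ortho benzyloxy groups, which is the problem the target poses in the first place. A7 needs a long regiocontrolled synthesis. The aryne terminus C4a is flanked by the bulky naphthyl group, so sterics oppose the electronic preference. Ketene acetals also give (2+2) adducts with arynes.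
- Comparison: this road is better after the key step (fewer steps, no oxidation). The chosen plan sets against this a biaryl bond made without any coupling and no hexasubstituted benzene precursor.

Key step: step 13

## Route

Step 1
Reactants: 1 4-(benzyloxy)-3-methoxybenzaldehyde
Product: 2 4-(benzyloxy)-2-bromo-5-methoxybenzaldehyde
Conditions: Br2, NaOAc, AcOH, rt
Reagents that add atoms: bromine, BrBr
Why: Electrophilic aromatic bromination goes para to the methoxy group and ortho to the formyl group, the usual outcome for 3,4-dialkoxybenzaldehydes; the bromine blocks the position at which the later ring closure would otherwise occur.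

Step 2
Reactants: 2 4-(benzyloxy)-2-bromo-5-methoxybenzaldehyde; 3 dimethyl succinate
Product: 4 (E)-4-[4-(benzyloxy)-2-bromo-5-methoxyphenyl]-3-(methoxycarbonyl)but-3-enoic acid
Conditions: NaOMe, MeOH, reflux; then aq. HCl
Reagents that add atoms: none
Why: Stobbe condensation; aldol addition, lactonisation and base-induced ring opening give the alkylidene half-ester, with the aryl group cis to the CH2CO2H arm as the later ring closure requires.

Step 3
Reactants: 4 (E)-4-[4-(benzyloxy)-2-bromo-5-methoxyphenyl]-3-(methoxycarbonyl)but-3-enoic acid
Product: 5 methyl 4-acetoxy-6-(benzyloxy)-8-bromo-5-methoxy-2-naphthoate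
Conditions: Ac2O, NaOAc, reflux
Reagents that add atoms: acetic anhydride, CC(=O)OC(C)=O
Why: Second half of the Stobbe naphthol synthesis: the mixed anhydride cyclises (ketene formation and 6π-electrocyclisation) onto the only free ortho position and the naphthol is acetylated in situ. The bromine forces closure on the methoxy side, which sets the 5'-OMe/6'-OBn pattern of half B.

Step 4
Reactants: 5 methyl 4-acetoxy-6-(benzyloxy)-8-bromo-5-methoxy-2-naphthoate
Product: 7 methyl 4,6-bis(benzyloxy)-8-bromo-5-methoxy-2-naphthoate, via free naphthol 6 (not isolated)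
Conditions: K2CO3, MeOH, rt; evaporate; BnBr, K2CO3, DMF, rt
Reagents that add atoms: benzyl bromide, BrCc1ccccc1
Why: Carbonate methanolysis of the aryl acetate followed by Williamson benzylation of the naphthoxide replaces the base-labile acetate by an ether that survives hydride, organolithium and heat.

Step 5
Reactants: 7 methyl 4,6-bis(benzyloxy)-8-bromo-5-methoxy-2-naphthoate
Product: 8 [4,6-bis(benzyloxy)-8-bromo-5-methoxynaphthalen-2-yl]methanol
Conditions: LiAlH4, THF, 0 °C
Reagents that add atoms: none
Why: Hydride reduction of the methyl ester to the primary alcohol; at 0 °C LiAlH4 leaves the aryl bromide and the benzyl ethers untouched.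

Step 6
Reactants: 8 [4,6-bis(benzyloxy)-8-bromo-5-methoxynaphthalen-2-yl]methanol
Product: 9 1,7-bis(benzyloxy)-5-bromo-3-(bromomethyl)-8-methoxynaphthalene
Conditions: CBr4, PPh3, CH2Cl2, 0 °C
Reagents that add atoms: carbon tetrabromide, BrC(Br)(Br)Br
Why: Appel bromination converts the primary benzylic alcohol into the bromide under neutral conditions that spare the benzyl ethers.

Step 7
Reactants: 9 1,7-bis(benzyloxy)-5-bromo-3-(bromomethyl)-8-methoxynaphthalene
Product: 10 1,7-bis(benzyloxy)-8-methoxy-3-methylnaphthalene
Conditions: Bu3SnH (2.5 equiv), AIBN (cat.), PhMe, 100 °C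
Reagents that add atoms: none
Why: Radical chain reduction with Bu3SnH removes the benzylic and the aryl bromine in one operation, which turns the former ester carbon into the C2' methyl group and frees C8'; benzyl ethers are inert to stannyl radicals.

Step 8
Reactants: 10 1,7-bis(benzyloxy)-8-methoxy-3-methylnaphthalene
Product: 12 4,6-bis(benzyloxy)-5-methoxy-2-methyl-1-naphthaldehyde, via iminium salt 11 (not isolated)
Conditions: POCl3, DMF, 0 to 80 °C; then aq. NaOAc
Reagents that add atoms: N,N-dimethylformamide, CN(C)C=O; water, O
Why: Vilsmeier–Haack formylation at the alpha position para to the C4' benzyloxy group and ortho to the methyl group (future C1'), the most electron-rich site. The other para-alkoxy alpha position (C8') is served only by the C5' methoxy group, which is twisted out of conjugation by its two neighbours. Aqueous work-up hydrolyses iminium salt 11 to the aldehyde.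

Step 9
Reactants: 12 4,6-bis(benzyloxy)-5-methoxy-2-methyl-1-naphthaldehyde
Product: 13 4,6-bis(benzyloxy)-1-ethynyl-5-methoxy-2-methylnaphthalene
Conditions: dimethyl (1-diazo-2-oxopropyl)phosphonate, K2CO3, MeOH–THF, rt
Reagents that add atoms: dimethyl (1-diazo-2-oxopropyl)phosphonate, COP(=O)(OC)C(=[N+]=[N-])C(C)=O
Why: Ohira–Bestmann (Seyferth–Gilbert) homologation converts the aldehyde into the terminal alkyne under mild carbonate conditions through an alkylidene carbene 1,2-shift.

Step 10
Reactants: 13 4,6-bis(benzyloxy)-1-ethynyl-5-methoxy-2-methylnaphthalene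
Product: 15 ({[4,6-bis(benzyloxy)-5-methoxy-2-methylnaphthalen-1-yl]ethynyl}oxy)tri(propan-2-yl)silane, via lithium ynolate 14 (not isolated)
Conditions: LiHMDS, THF, −78 °C; t-BuOOLi (from t-BuOOH, LiHMDS), −78 to 0 °C; TIPSOTf, −78 °C
Reagents that add atoms: tert-butyl hydroperoxide, CC(C)(C)OO; triisopropylsilyl trifluoromethanesulfonate, CC(C)[Si](OS(=O)(=O)C(F)(F)F)(C(C)C)C(C)C
Why: The lithium acetylide takes up electrophilic oxygen from lithium tert-butyl peroxide to give the ynolate, which the hard, bulky silyl triflate traps on oxygen; this is the established route from terminal alkynes to triisopropylsilyl ynol ethers. It avoids any carbonyl addition at the hindered C1' position.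

Step 11
Reactants: 16 5-methylcyclohexane-1,3-dione; 17 malonyl dichloride
Product: 18 4-hydroxy-7-methyl-7,8-dihydro-2H-chromene-2,5(6H)-dione (racemic)
Conditions: CHCl3, reflux
Reagents that add atoms: none
Why: C-acylation of the dione at its central carbon and O-acylation of the enol by the second acid chloride build the fused 4-hydroxy-2-pyrone, the standard pyrone synthesis from 1,3-dicarbonyl compounds and malonyl dichloride. The symmetric dione allows one constitution only.

Step 12
Reactants: 18 4-hydroxy-7-methyl-7,8-dihydro-2H-chromene-2,5(6H)-dione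
Product: 19 4-methoxy-7-methyl-7,8-dihydro-2H-chromene-2,5(6H)-dione (racemic)
Conditions: Me2SO4, K2CO3, acetone, reflux
Reagents that add atoms: dimethyl sulfate, COS(=O)(=O)OC
Why: O-methylation of the acidic 4-hydroxy-2-pyrone with a hard methylating agent and carbonate gives the 4-methoxy-2-pyrone, as is routine for this class.

Step 13
Reactants: 19 4-methoxy-7-methyl-7,8-dihydro-2H-chromene-2,5(6H)-dione; 15 ({[4,6-bis(benzyloxy)-5-methoxy-2-methylnaphthalen-1-yl]ethynyl}oxy)tri(propan-2-yl)silane
Product: 21 5-[4,6-bis(benzyloxy)-5-methoxy-2-methylnaphthalen-1-yl]-8-methoxy-3-methyl-6-{[tri(propan-2-yl)silyl]oxy}-3,4-dihydronaphthalen-1(2H)-one, via bridged lactone 20 (not isolated)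
Conditions: 15 (1.5 equiv), PhMe, 110–130 °C, sealed tube
Reagents that add atoms: none
Why: Inverse-electron-demand Diels–Alder addition of the electron-rich siloxyalkyne to the pyrone diene (pyrone C3=C4–C5=C6) gives bridged lactone 20, which loses CO2 by retro-Diels–Alder reaction and leaves benzene ring A1; the closest known reaction type is the cycloaddition of coumalate-type 5-acyl-2-pyrones with ynamines, alkoxyalkynes and siloxyalkynes followed by CO2 extrusion. Ring A1 closes by intermolecular (4+2) cycloaddition that forms C4–C4a and C2–C3, and it becomes aromatic when the O–C(=O) bridge leaves. The selectivity needed is regiochemical: the aryl-bearing alkyne carbon is the nucleophilic β-carbon of the ynol ether and bonds to pyrone C6, the electrophilic terminus that is β to the ring ketone and δ to the lactone carbonyl, while the oxygen-bearing alkyne carbon pairs with pyrone C3, the enol-ether β-carbon of the 4-methoxy group. The cyclohexenone ring holds the ketone s-trans to the C5=C6 bond, so a hetero-Diels–Alder reaction of the enone cannot compete, and a (2+2) adduct at C5=C6 can revert whereas CO2 loss is irreversible. No new stereocentre is set: the C6 methyl centre comes in racemic from 19, and the hindered axis forms as a mixture of atropisomeric diastereomers that converge once ring A2 is aromatic. The silyl group ends as the C3 aryl silyl ether, so C1–OMe, C3–OSi and the C8 carbonyl are differentiated without a protecting-group step.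

Step 14
Reactants: 21 5-[4,6-bis(benzyloxy)-5-methoxy-2-methylnaphthalen-1-yl]-8-methoxy-3-methyl-6-{[tri(propan-2-yl)silyl]oxy}-3,4-dihydronaphthalen-1(2H)-one
Product: 23 5-[4,6-bis(benzyloxy)-5-methoxy-2-methylnaphthalen-1-yl]-8-methoxy-3-methyl-6-{[tri(propan-2-yl)silyl]oxy}naphthalen-1-ol, via trimethylsilyl enol ether 22 (not isolated)
Conditions: TMSOTf, Et3N, CH2Cl2, 0 °C; then Pd(OAc)2 (1.1 equiv), MeCN, rt
Reagents that add atoms: none
Why: Saegusa–Ito oxidation: soft enolisation toward C7, the only enolisable side, gives silyl enol ether 22, and Pd(OAc)2 converts it by β-hydride elimination from C6 into the C6=C7 enone, the keto tautomer of the C8 naphthol, which tautomerises at once. The oxidant acts on the enol ether and not on the electron-rich arenes, and aromatisation removes the C6 stereocentre so the diastereomers converge to one racemate.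

Step 15
Reactants: 23 5-[4,6-bis(benzyloxy)-5-methoxy-2-methylnaphthalen-1-yl]-8-methoxy-3-methyl-6-{[tri(propan-2-yl)silyl]oxy}naphthalen-1-ol
Product: 24 5-[4,6-bis(benzyloxy)-5-methoxy-2-methylnaphthalen-1-yl]-8-methoxy-3-methylnaphthalene-1,6-diol
Conditions: TBAF, AcOH, THF, 0 °C
Reagents that add atoms: none
Why: Fluoride cleaves the aryl silyl ether; the acetic acid buffer keeps the electron-rich naphthoxide from air oxidation, and benzyl and methyl ethers are inert.

Step 16
Reactants: 24 5-[4,6-bis(benzyloxy)-5-methoxy-2-methylnaphthalen-1-yl]-8-methoxy-3-methylnaphthalene-1,6-diol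
Product: 25 5-(4,6-dihydroxy-5-methoxy-2-methylnaphthalen-1-yl)-8-methoxy-3-methylnaphthalene-1,6-diol (CNP0147277.0, racemic axis)
Conditions: H2 (1 atm), Pd/C, EtOAc–MeOH, rt
Reagents that add atoms: none
Why: Hydrogenolysis of the two benzyl ethers over Pd/C leaves aryl methyl ethers and the naphthalene rings untouched and needs only filtration and evaporation, which suits the oxidation-prone tetraphenol.

## Compound list

1 | 4-(benzyloxy)-3-methoxybenzaldehyde (O-benzylvanillin) | O=Cc1ccc(OCc2ccccc2)c(OC)c1 | starting material
2 | 4-(benzyloxy)-2-bromo-5-methoxybenzaldehyde | O=Cc1cc(OC)c(OCc2ccccc2)cc1Br | intermediate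
3 | dimethyl succinate | COC(=O)CCC(=O)OC | starting material
4 | (E)-4-[4-(benzyloxy)-2-bromo-5-methoxyphenyl]-3-(methoxycarbonyl)but-3-enoic acid | OC(=O)C/C(C(=O)OC)=C\c1cc(OC)c(OCc2ccccc2)cc1Br | intermediate
5 | methyl 4-acetoxy-6-(benzyloxy)-8-bromo-5-methoxy-2-naphthoate | COC(=O)c1cc(OC(C)=O)c2c(OC)c(OCc3ccccc3)cc(Br)c2c1 | intermediate
6 | methyl 6-(benzyloxy)-8-bromo-4-hydroxy-5-methoxy-2-naphthoate (free naphthol, not isolated) | COC(=O)c1cc(O)c2c(OC)c(OCc3ccccc3)cc(Br)c2c1 | intermediate
7 | methyl 4,6-bis(benzyloxy)-8-bromo-5-methoxy-2-naphthoate | COC(=O)c1cc(OCc2ccccc2)c2c(OC)c(OCc3ccccc3)cc(Br)c2c1 | intermediate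
8 | [4,6-bis(benzyloxy)-8-bromo-5-methoxynaphthalen-2-yl]methanol | OCc1cc(OCc2ccccc2)c2c(OC)c(OCc3ccccc3)cc(Br)c2c1 | intermediate
9 | 1,7-bis(benzyloxy)-5-bromo-3-(bromomethyl)-8-methoxynaphthalene | BrCc1cc(OCc2ccccc2)c2c(OC)c(OCc3ccccc3)cc(Br)c2c1 | intermediate
10 | 1,7-bis(benzyloxy)-8-methoxy-3-methylnaphthalene | Cc1cc(OCc2ccccc2)c2c(OC)c(OCc3ccccc3)ccc2c1 | intermediate
11 | N-{[4,6-bis(benzyloxy)-5-methoxy-2-methylnaphthalen-1-yl]methylidene}-N-methylmethanaminium chloride (iminium salt, not isolated) | C[N+](C)=Cc1c(C)cc(OCc2ccccc2)c2c(OC)c(OCc3ccccc3)ccc12.[Cl-] | intermediate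
12 | 4,6-bis(benzyloxy)-5-methoxy-2-methyl-1-naphthaldehyde | O=Cc1c(C)cc(OCc2ccccc2)c2c(OC)c(OCc3ccccc3)ccc12 | intermediate
13 | 4,6-bis(benzyloxy)-1-ethynyl-5-methoxy-2-methylnaphthalene | C#Cc1c(C)cc(OCc2ccccc2)c2c(OC)c(OCc3ccccc3)ccc12 | intermediate
14 | lithium 2-[4,6-bis(benzyloxy)-5-methoxy-2-methylnaphthalen-1-yl]ethyn-1-olate (lithium ynolate, not isolated) | [Li+].[O-]C#Cc1c(C)cc(OCc2ccccc2)c2c(OC)c(OCc3ccccc3)ccc12 | intermediate
15 | ({[4,6-bis(benzyloxy)-5-methoxy-2-methylnaphthalen-1-yl]ethynyl}oxy)tri(propan-2-yl)silane | CC(C)[Si](OC#Cc1c(C)cc(OCc2ccccc2)c2c(OC)c(OCc3ccccc3)ccc12)(C(C)C)C(C)C | intermediate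
16 | 5-methylcyclohexane-1,3-dione | CC1CC(=O)CC(=O)C1 | starting material
17 | malonyl dichloride | O=C(Cl)CC(=O)Cl | starting material
18 | 4-hydroxy-7-methyl-7,8-dihydro-2H-chromene-2,5(6H)-dione (racemic) | OC1=CC(=O)OC2=C1C(=O)CC(C)C2 | intermediate
19 | 4-methoxy-7-methyl-7,8-dihydro-2H-chromene-2,5(6H)-dione (racemic) | COC1=CC(=O)OC2=C1C(=O)CC(C)C2 | intermediate
20 | bridged lactone: 2-oxabicyclo[2.2.2]octa-5,7-dien-3-one adduct of 19 and 15, lactone bridge from pyrone C3 to pyrone C6, aryl on the alkene carbon bonded to pyrone C6, silyloxy on the alkene carbon bonded to pyrone C3 (stereoisomer mixture, not isolated) | COC1=C2C(=O)CC(C)CC23OC(=O)C1C(O[Si](C(C)C)(C(C)C)C(C)C)=C3c1c(C)cc(OCc2ccccc2)c2c(OC)c(OCc3ccccc3)ccc12 | intermediate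
21 | 5-[4,6-bis(benzyloxy)-5-methoxy-2-methylnaphthalen-1-yl]-8-methoxy-3-methyl-6-{[tri(propan-2-yl)silyl]oxy}-3,4-dihydronaphthalen-1(2H)-one (racemic at C3 of this name, atropisomer mixture) | COc1cc(O[Si](C(C)C)(C(C)C)C(C)C)c(-c2c(C)cc(OCc3ccccc3)c3c(OC)c(OCc4ccccc4)ccc23)c2CC(C)CC(=O)c12 | intermediate
22 | ({5-[4,6-bis(benzyloxy)-5-methoxy-2-methylnaphthalen-1-yl]-8-methoxy-3-methyl-6-{[tri(propan-2-yl)silyl]oxy}-3,4-dihydronaphthalen-1-yl}oxy)trimethylsilane (not isolated) | COc1cc(O[Si](C(C)C)(C(C)C)C(C)C)c(-c2c(C)cc(OCc3ccccc3)c3c(OC)c(OCc4ccccc4)ccc23)c2CC(C)C=C(O[Si](C)(C)C)c12 | intermediate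
23 | 5-[4,6-bis(benzyloxy)-5-methoxy-2-methylnaphthalen-1-yl]-8-methoxy-3-methyl-6-{[tri(propan-2-yl)silyl]oxy}naphthalen-1-ol (racemic axis) | COc1cc(O[Si](C(C)C)(C(C)C)C(C)C)c(-c2c(C)cc(OCc3ccccc3)c3c(OC)c(OCc4ccccc4)ccc23)c2cc(C)cc(O)c12 | intermediate
24 | 5-[4,6-bis(benzyloxy)-5-methoxy-2-methylnaphthalen-1-yl]-8-methoxy-3-methylnaphthalene-1,6-diol (racemic axis) | COc1cc(O)c(-c2c(C)cc(OCc3ccccc3)c3c(OC)c(OCc4ccccc4)ccc23)c2cc(C)cc(O)c12 | intermediate
25 | 5-(4,6-dihydroxy-5-methoxy-2-methylnaphthalen-1-yl)-8-methoxy-3-methylnaphthalene-1,6-diol (CNP0147277.0, racemic axis) | COc1cc(O)c(-c2c(C)cc(O)c3c(OC)c(O)ccc23)c2cc(C)cc(O)c12 | target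

## Step count and risks

Total step count: 16. Longest linear sequence: 14 steps (steps 1 to 10, then 13 to 16, from compound 1). The pyrone branch (steps 11 and 12) has two steps.

**Step 13 (key step).** The cycloaddition may be too slow at temperatures the ynol ether tolerates. The 4-methoxy group donates into the diene, and the forming C4–C4a bond joins two fully substituted carbons. Thermal isomerisation of the siloxyalkyne to a silylketene, or (2+2) addition at the enone bond, could then take over.
Fallback: keep the same two bonds but use an alkene-level two-carbon partner that aromatises by elimination. The fallback sets out from alkyne 13. Ynolate 14 is generated as in step 10 and quenched with aqueous acid to give 2-[4,6-bis(benzyloxy)-5-methoxy-2-methylnaphthalen-1-yl]acetic acid F1. Double deprotonation with LiHMDS and silylation with TMSCl give the ketene bis(trimethylsilyl) acetal F2, a more nucleophilic and thermally robust partner. Heating F2 with pyrone 19 should lead, through (4+2) addition of the same regiochemistry, loss of CO2, loss of trimethylsilanol and aqueous work-up, to 5-[4,6-bis(benzyloxy)-5-methoxy-2-methylnaphthalen-1-yl]-6-hydroxy-8-methoxy-3-methyl-3,4-dihydronaphthalen-1(2H)-one F3. Silylation with TIPSOTf and 2,6-lutidine returns to the route at compound 21.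

**Step 8.** Regioselectivity of the formylation may be poor. Competing attack at C8', the alpha position para to the C5' methoxy group, would give an isomeric aldehyde that is hard to separate.
Fallback: keep the blocking bromine through the formylation. The fallback sets out from dibromide 9. LiBHEt3 reduces only the benzylic bromide and gives 1,7-bis(benzyloxy)-5-bromo-8-methoxy-3-methylnaphthalene F4. Rieche formylation (Cl2CHOMe, SnCl4, −78 °C) can then occur only at C1', though next to the peri bromine, and gives 4,6-bis(benzyloxy)-8-bromo-5-methoxy-2-methyl-1-naphthaldehyde F5. Hydrodebromination with HCO2Na and catalytic Pd(PPh3)4 in DMF, which does not cleave benzyl ethers, returns to the route at aldehyde 12.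

**Step 10.** Oxygen transfer to the acetylide may be incomplete, with reprotonation to 13 on work-up, and the silyl ynol ether may hydrolyse during purification.
Fallback: reach the ynolate by Kowalski rearrangement instead of acetylide oxidation. The fallback sets out from aldehyde 12. Addition of LiCHBr2 (from CH2Br2 and LiTMP, −78 °C) gives 1-[4,6-bis(benzyloxy)-5-methoxy-2-methylnaphthalen-1-yl]-2,2-dibromoethan-1-ol F6. Oxidation with Dess–Martin periodinane gives 1-[4,6-bis(benzyloxy)-5-methoxy-2-methylnaphthalen-1-yl]-2,2-dibromoethan-1-one F7. LiHMDS and then n-BuLi effect enolisation, bromine–lithium exchange and 1,2-aryl shift, and the route is rejoined at ynolate 14, which is silylated to 15 as in step 10.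

**Step 14.** The oxidation may stall at the silyl enol ether or ketone stage, because palladium and the single C6 hydrogen must become syn for β-hydride elimination; palladation of the electron-rich arenes is a second possible drain.
Fallback: halogenation and elimination in place of palladium oxidation. The fallback sets out from silyl enol ether 22. NBS in THF at −78 °C gives 2-bromo-5-[4,6-bis(benzyloxy)-5-methoxy-2-methylnaphthalen-1-yl]-8-methoxy-3-methyl-6-{[tri(propan-2-yl)silyl]oxy}-3,4-dihydronaphthalen-1(2H)-one F8. Li2CO3 and LiBr in DMF at 120 °C eliminate HBr, and the route is rejoined at naphthol 23.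

## Further compounds

F1 | step 13 | 2-[4,6-bis(benzyloxy)-5-methoxy-2-methylnaphthalen-1-yl]acetic acid | OC(=O)Cc1c(C)cc(OCc2ccccc2)c2c(OC)c(OCc3ccccc3)ccc12
F2 | step 13 | ({2-[4,6-bis(benzyloxy)-5-methoxy-2-methylnaphthalen-1-yl]ethene-1,1-diyl}bis(oxy))bis(trimethylsilane) | C[Si](C)(C)OC(O[Si](C)(C)C)=Cc1c(C)cc(OCc2ccccc2)c2c(OC)c(OCc3ccccc3)ccc12
F3 | step 13 | 5-[4,6-bis(benzyloxy)-5-methoxy-2-methylnaphthalen-1-yl]-6-hydroxy-8-methoxy-3-methyl-3,4-dihydronaphthalen-1(2H)-one | COc1cc(O)c(-c2c(C)cc(OCc3ccccc3)c3c(OC)c(OCc4ccccc4)ccc23)c2CC(C)CC(=O)c12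
F4 | step 8 | 1,7-bis(benzyloxy)-5-bromo-8-methoxy-3-methylnaphthalene | Cc1cc(OCc2ccccc2)c2c(OC)c(OCc3ccccc3)cc(Br)c2c1
F5 | step 8 | 4,6-bis(benzyloxy)-8-bromo-5-methoxy-2-methyl-1-naphthaldehyde | O=Cc1c(C)cc(OCc2ccccc2)c2c(OC)c(OCc3ccccc3)cc(Br)c12
F6 | step 10 | 1-[4,6-bis(benzyloxy)-5-methoxy-2-methylnaphthalen-1-yl]-2,2-dibromoethan-1-ol (racemic) | OC(C(Br)Br)c1c(C)cc(OCc2ccccc2)c2c(OC)c(OCc3ccccc3)ccc12
F7 | step 10 | 1-[4,6-bis(benzyloxy)-5-methoxy-2-methylnaphthalen-1-yl]-2,2-dibromoethan-1-one | O=C(C(Br)Br)c1c(C)cc(OCc2ccccc2)c2c(OC)c(OCc3ccccc3)ccc12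
F8 | step 14 | 2-bromo-5-[4,6-bis(benzyloxy)-5-methoxy-2-methylnaphthalen-1-yl]-8-methoxy-3-methyl-6-{[tri(propan-2-yl)silyl]oxy}-3,4-dihydronaphthalen-1(2H)-one | COc1cc(O[Si](C(C)C)(C(C)C)C(C)C)c(-c2c(C)cc(OCc3ccccc3)c3c(OC)c(OCc4ccccc4)ccc23)c2CC(C)C(Br)C(=O)c12
A1 | alternative 1 | methyl 7-(benzyloxy)-4-[2,5-bis(benzyloxy)-4-methoxy-7-methylnaphthalen-1-yl]-1-hydroxy-8-methoxy-3-methyl-2-naphthoate | COC(=O)c1c(C)c(-c2c(OCc3ccccc3)cc(OC)c3c(OCc4ccccc4)cc(C)cc23)c2ccc(OCc3ccccc3)c(OC)c2c1O
A2 | alternative 1 | 6-(benzyloxy)-3-[2,5-bis(benzyloxy)-4-methoxy-7-methylnaphthalen-1-yl]-7-methoxy-2-benzofuran-1(3H)-one | COc1c(OCc2ccccc2)ccc2C(c3c(OCc4ccccc4)cc(OC)c4c(OCc5ccccc5)cc(C)cc34)OC(=O)c12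
A3 | alternative 1 | methyl (E)-but-2-enoate (methyl crotonate) | C/C=C/C(=O)OC
A4 | alternative 2 | 5-[4,6-bis(benzyloxy)-5-methoxy-2-methylnaphthalen-1-yl]-6,8-dihydroxy-3-methyl-3,4-dihydronaphthalen-1(2H)-one | Oc1cc(O)c(-c2c(C)cc(OCc3ccccc3)c3c(OC)c(OCc4ccccc4)ccc23)c2CC(C)CC(=O)c12
A5 | alternative 2 | methyl 4-[4,6-bis(benzyloxy)-5-methoxy-2-methylnaphthalen-1-yl]-4-(5-methyl-3-oxocyclohex-1-en-1-yl)-3-oxobutanoate | COC(=O)CC(=O)C(C1=CC(=O)CC(C)C1)c1c(C)cc(OCc2ccccc2)c2c(OC)c(OCc3ccccc3)ccc12
A6 | alternative 3 | 6-(benzyloxy)-5-[4,6-bis(benzyloxy)-5-methoxy-2-methylnaphthalen-1-yl]-8-methoxy-3-methylnaphthalen-1-ol | COc1cc(OCc2ccccc2)c(-c2c(C)cc(OCc3ccccc3)c3c(OC)c(OCc4ccccc4)ccc23)c2cc(C)cc(O)c12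
A7 | alternative 3 | 4-(benzyloxy)-3-[4,6-bis(benzyloxy)-5-methoxy-2-methylnaphthalen-1-yl]-6-methoxy-2-(trimethylsilyl)phenyl trifluoromethanesulfonate | COc1cc(OCc2ccccc2)c(-c2c(C)cc(OCc3ccccc3)c3c(OC)c(OCc4ccccc4)ccc23)c([Si](C)(C)C)c1OS(=O)(=O)C(F)(F)F
A8 | alternative 3 | [(1-methoxy-3-methylbuta-1,3-dien-1-yl)oxy]trimethylsilane | COC(O[Si](C)(C)C)=CC(C)=C
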